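**Strategy.** Locants: ring C1 (carries the side chain), C2 (CH2), C3/C4 (epoxide CH and C–CH3), C5 (angelate carbinol), C6 (free carbinol); side chain C7 (=CH2 carbon), C8 (angelate carbinol), C10 (side-chain epoxide CH). The cyclohexane is disconnected across C1–C6 and C2–C3. The oxygen-bearing carbons C5 and C8 are 1,5-related through C6–C1–C7, so one silicon atom can bridge their oxygens. A type 2 intramolecular Diels–Alder reaction of the silylene-tethered 1,2-dioxygenated diene (C3=C4–C5=C6) and vinyl ketone (C1=C2) then forms both bonds, enforces the otherwise disfavoured regiochemistry and sets C1 and C6 from C8. Saegusa oxidation removes the tether; C8 is inverted during Mitsunobu angeloylation.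

Key step: step 8

Assumption: 5-methylhex-4-enoic acid, (4R)-4-benzyl-1,3-oxazolidin-2-one, angelic acid and iPr2Si(OTf)2 are taken as commercially available.

Step 1
Reactants: 1 2-chloro-N-methoxy-N-methylacetamide; 2 4-methoxybenzyl alcohol
Product: 3 N-methoxy-2-[(4-methoxybenzyl)oxy]-N-methylacetamide
Conditions: NaH, Bu4NI (cat.), THF, 0 °C to rt
Reagents that add atoms: none
Why: Williamson etherification, in which the alkoxide of 2 displaces the activated α-chloride of 1 by SN2 while the Weinreb amide resists acyl substitution.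

Step 2
Reactants: 3 N-methoxy-2-[(4-methoxybenzyl)oxy]-N-methylacetamide
Product: 4 1-[(4-methoxybenzyl)oxy]-3-methylbut-3-en-2-one
Conditions: CH2=C(CH3)MgBr, THF, −78 to 0 °C; inverse quench into cold aq. NH4Cl
Reagents that add atoms: isopropenylmagnesium bromide, C=C(C)[Mg]Br
Why: Weinreb ketone synthesis, in which the magnesium chelate of the tetrahedral adduct prevents a second addition and releases the isopropenyl ketone on quench.

Step 3
Reactants: 5 5-methylhex-4-enoic acid; 6 (4R)-4-benzyl-1,3-oxazolidin-2-one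
Product: 8 (4R)-4-benzyl-3-(5-methylhex-4-enoyl)-1,3-oxazolidin-2-one, via mixed pivalic anhydride 7 (not isolated)
Conditions: pivaloyl chloride, Et3N, THF, −20 °C; then 6, LiCl, −20 °C to rt
Reagents that add atoms: none
Why: N-acylation of the oxazolidinone through a mixed anhydride, which is attacked at the less hindered (non-pivaloyl) carbonyl.

Step 4
Reactants: 8 (4R)-4-benzyl-3-(5-methylhex-4-enoyl)-1,3-oxazolidin-2-one
Product: 10 (4R)-4-benzyl-3-[(2R)-2-hydroxy-5-methylhex-4-enoyl]-1,3-oxazolidin-2-one, via sodium (Z)-enolate 9 (not isolated)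
Conditions: NaN(SiMe3)2, THF, −78 °C; 2-(phenylsulfonyl)-3-phenyloxaziridine, −78 °C; camphorsulfonic acid quench
Reagents that add atoms: 2-(phenylsulfonyl)-3-phenyloxaziridine, O=S(=O)(c1ccccc1)N1OC1c1ccccc1
Why: Evans–Davis asymmetric enolate hydroxylation, in which the chelated (Z)-enolate takes oxygen on the face opposite the benzyl group, so the (R)-auxiliary should give the (R)-carbinol (future C8) while the unactivated alkene is left alone.

Step 5
Reactants: 10 (4R)-4-benzyl-3-[(2R)-2-hydroxy-5-methylhex-4-enoyl]-1,3-oxazolidin-2-one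
Product: 11 (2R)-2-hydroxy-N-methoxy-N,5-dimethylhex-4-enamide
Conditions: MeNH(OMe)·HCl, AlMe3, CH2Cl2, 0 °C to rt; aq. potassium sodium tartrate work-up
Reagents that add atoms: N,O-dimethylhydroxylamine hydrochloride, CNOC.Cl
Why: aluminium-amide transamidation (Weinreb amide formation) at the exocyclic imide carbonyl, which releases the auxiliary without touching the carbinol stereocenter.

Step 6
Reactants: 11 (2R)-2-hydroxy-N-methoxy-N,5-dimethylhex-4-enamide
Product: 12 (4R)-4-hydroxy-7-methylocta-1,6-dien-3-one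
Conditions: CH2=CHMgBr (3.5 equiv), THF, −78 to 0 °C; inverse quench into cold aq. NH4Cl; BHT, used promptly
Reagents that add atoms: vinylmagnesium bromide, C=C[Mg]Br
Why: Weinreb ketone synthesis on the magnesium alkoxide of the α-hydroxy amide, where the chelate prevents over-addition and the cold inverse quench keeps the released amine from adding to the vinyl ketone.

Step 7
Reactants: 4 1-[(4-methoxybenzyl)oxy]-3-methylbut-3-en-2-one; 12 (4R)-4-hydroxy-7-methylocta-1,6-dien-3-one
Product: 14 (4R)-4-[({[(1Z)-1-[(4-methoxybenzyl)oxy]-3-methylbuta-1,3-dien-2-yl]oxy}di(propan-2-yl)silyl)oxy]-7-methylocta-1,6-dien-3-one, via enoxysilyl triflate 13 (not isolated)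
Conditions: iPr2Si(OTf)2 (1.0 equiv), Et3N, CH2Cl2, −78 to −40 °C; then 12, 2,6-lutidine, −78 to 0 °C; filtered through Et3N-deactivated silica and used directly
Reagents that add atoms: diisopropylsilyl bis(trifluoromethanesulfonate), CC(C)[Si](OS(=O)(=O)C(F)(F)F)(OS(=O)(=O)C(F)(F)F)C(C)C
Why: soft enolisation and O-silylation of the α-alkoxy ketone should give the (Z)-enol ether (both oxygens cis), and the remaining Si–OTf then silylates the secondary alcohol of 12 to give an unsymmetrical silylene bis-ether as a temporary silicon tether.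

Step 8
Reactants: 14 tethered triene (silylene bis-ether of the dienol of 4 and of 12)
Product: 15 (5R,7R,11R)-11-[(4-methoxybenzyl)oxy]-10-methyl-5-(3-methylbut-2-en-1-yl)-3,3-di(propan-2-yl)-2,4-dioxa-3-silabicyclo[5.3.1]undec-1(10)-en-6-one
Conditions: toluene (0.005 M), BHT (cat.), 80 °C
Reagents that add atoms: none
Why: Concerted, asynchronous [4+2] cycloaddition of the tethered diene C3=C4–C5=C6 onto the vinyl ketone C1=C2, i.e. a type 2 intramolecular Diels–Alder reaction with a disposable silylene tether, the closest precedent being silicon- and ester-tethered type 2 cycloadditions that give bridgehead enol ethers. The cyclohexene is closed by the cycloaddition itself, and the eight-membered ring C5–O–Si–O–C8–C7–C1–C6 closes with it as a bridge, giving a bicyclo[5.3.1] bridgehead enol silyl ether. The five-atom tether from the internal diene carbon C5 reaches C1 only if C1 bonds to the adjacent terminus C6, which enforces the 1,3 regiochemistry against the para preference of a 2-siloxy diene and holds the C7 carbonyl endo. C6 is set by the (Z)-enol ether geometry (PMB-oxy outside, hence cis to C7 on the new ring). C1 is set by C8: in the s-cis enone the C8–H should take the in-plane position next to the C6–OPMB group (A1,3-type strain), the tethered oxygen faces the diene and the prenyl CH2 points away, so (R)-C8 should expose the face that gives the C1 and C6 configurations of the target. The step needs regio-, endo- and facial selectivity; the tether secures the first two, the C8 substituent pattern the third, and high dilution suppresses intermolecular cycloaddition.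

Step 9
Reactants: 15 bicyclic ketone
Product: 16 (5R,7S,11R)-11-[(4-methoxybenzyl)oxy]-10-methyl-6-methylidene-5-(3-methylbut-2-en-1-yl)-3,3-di(propan-2-yl)-2,4-dioxa-3-silabicyclo[5.3.1]undec-1(10)-ene
Conditions: Cp2TiMe2, toluene/THF, 65 °C, dark
Reagents that add atoms: dimethyltitanocene, C[Ti](C)(C1C=CC=C1)C1C=CC=C1
Why: Petasis methylenation, in which thermally generated Cp2Ti=CH2 converts the C7 ketone into the methylidene group through an oxatitanacyclobutane under non-basic conditions, done at this stage because the C5 carbonyl is still masked as the enol silyl ether.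

Step 10
Reactants: 16 methylidene bicycle
Product: 18 (5S,6R)-5-[(3R)-3-hydroxy-6-methylhepta-1,5-dien-2-yl]-6-[(4-methoxybenzyl)oxy]-2-methylcyclohex-2-en-1-one, via silyl acetate enone 17 (not isolated)
Conditions: Pd(OAc)2 (1.2 equiv), MeCN, rt to 40 °C; then HF·pyridine, THF/pyridine, 0 °C
Reagents that add atoms: none
Why: Saegusa–Ito oxidation, in which silicon-to-palladium transfer gives the C4 palladium enolate and β-hydride elimination toward C3 should give the conjugated endocyclic enone while opening the tether, after which fluoride removes the residual silyl group from the C8 oxygen.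

Step 11
Reactants: 18 hydroxy enone; 19 angelic acid, (2Z)-2-methylbut-2-enoic acid
Product: 20 (3S)-2-{(1S,2R)-2-[(4-methoxybenzyl)oxy]-4-methyl-3-oxocyclohex-4-en-1-yl}-6-methylhepta-1,5-dien-3-yl (2Z)-2-methylbut-2-enoate
Conditions: PPh3, DIAD (betaine pre-formed), toluene, 0 °C to rt
Reagents that add atoms: none
Why: Mitsunobu esterification, in which SN2 displacement of the alkoxyphosphonium by angelate inverts C8 from (R) to the (S) configuration of the target under neutral conditions that should preserve the (Z)-enoate.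

Step 12
Reactants: 20 angelate enone
Product: 21 (3S)-2-{(1S,2R,3S)-3-hydroxy-2-[(4-methoxybenzyl)oxy]-4-methylcyclohex-4-en-1-yl}-6-methylhepta-1,5-dien-3-yl (2Z)-2-methylbut-2-enoate
Conditions: NaBH4, CeCl3·7H2O, MeOH, −78 to −40 °C
Reagents that add atoms: none
Why: Luche 1,2-reduction, in which hydride should add axially to the half-chair (C1 substituent equatorial) anti to the pseudoaxial C6–OPMB group, giving the C5 alcohol cis to C6–O and to the C1 side chain.

Step 13
Reactants: 21 allylic alcohol
Product: 22 epoxy alcohol, the C3–C4 epoxide of 21 with the epoxide oxygen cis to the C5 hydroxyl (epoxide O, C5–OH, C6–OPMB and the C1 side chain all on one ring face)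
Conditions: VO(acac)2 (5 mol %), t-BuOOH (in decane), CH2Cl2, 0 °C to rt
Reagents that add atoms: tert-butyl hydroperoxide, CC(C)(C)OO
Why: vanadium-catalysed hydroxyl-directed epoxidation, which delivers oxygen to the C3=C4 face syn to the C5 hydroxyl and should leave the prenyl, methylidene and enoate alkenes untouched.

Step 14
Reactants: 22 epoxy alcohol; 19 angelic acid
Product: 24 bis-angelate PMB ether (22 acylated at the C5 oxygen), via angelic 2,4,6-trichlorobenzoic anhydride 23 (not isolated)
Conditions: 19, 2,4,6-trichlorobenzoyl chloride, Et3N, toluene, rt; then 22, toluene, 80 °C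
Reagents that add atoms: none
Why: Yamaguchi-type acylation through the mixed anhydride without a nucleophilic catalyst, which esterifies the hindered C5 hydroxyl with retention and should avoid Z-to-E isomerisation to the tiglate.

Step 15
Reactants: 24 bis-angelate PMB ether
Product: 25 bis-epoxide PMB ether (24 with the (R)-configured C10–C11 epoxide)
Conditions: D-fructose-derived Shi ketone (0.3 equiv), Oxone (2KHSO5·KHSO4·K2SO4), K2CO3, Bu4NHSO4, MeCN/CH2(OMe)2/aq. Na2B4O7 buffer, 0 °C
Reagents that add atoms: potassium peroxymonosulfate (from Oxone), OOS(=O)(=O)[O-].[K+]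
Why: Shi asymmetric epoxidation, in which the chiral dioxirane attacks the electron-rich trisubstituted prenyl alkene through the spiro transition state that should give the (R)-epoxide at C10, the methylidene and enoate alkenes being much less reactive.

Step 16
Reactants: 25 bis-epoxide PMB ether
Product: 26 CNP0296086.3 (target)
Conditions: DDQ, CH2Cl2/aqueous pH 7 phosphate buffer (KH2PO4/Na2HPO4), 0 °C
Reagents that add atoms: none
Why: oxidative cleavage of the 4-methoxybenzyl ether by DDQ under buffered neutral conditions, which should free the C6 hydroxyl without epoxide opening or acyl migration from the neighbouring C5 angelate.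

**Compound list**

1 | 2-chloro-N-methoxy-N-methylacetamide | CON(C)C(=O)CCl | starting material
2 | 4-methoxybenzyl alcohol | COc1ccc(CO)cc1 | starting material
3 | N-methoxy-2-[(4-methoxybenzyl)oxy]-N-methylacetamide | COc1ccc(COCC(=O)N(C)OC)cc1 | intermediate
4 | 1-[(4-methoxybenzyl)oxy]-3-methylbut-3-en-2-one | COc1ccc(COCC(=O)C(C)=C)cc1 | intermediate
5 | 5-methylhex-4-enoic acid | CC(C)=CCCC(=O)O | starting material
6 | (4R)-4-benzyl-1,3-oxazolidin-2-one | O=C1N[C@H](Cc2ccccc2)CO1 | starting material
7 | 5-methylhex-4-enoic pivalic anhydride (not isolated) | CC(C)=CCCC(=O)OC(=O)C(C)(C)C | intermediate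
8 | (4R)-4-benzyl-3-(5-methylhex-4-enoyl)-1,3-oxazolidin-2-one | CC(C)=CCCC(=O)N1[C@H](Cc2ccccc2)COC1=O | intermediate
9 | sodium (Z)-enolate of 8 (not isolated) | CC(C)=CC/C=C(\[O-])N1[C@H](Cc2ccccc2)COC1=O.[Na+] | intermediate
10 | (4R)-4-benzyl-3-[(2R)-2-hydroxy-5-methylhex-4-enoyl]-1,3-oxazolidin-2-one | CC(C)=CC[C@@H](O)C(=O)N1[C@H](Cc2ccccc2)COC1=O | intermediate
11 | (2R)-2-hydroxy-N-methoxy-N,5-dimethylhex-4-enamide | CC(C)=CC[C@@H](O)C(=O)N(C)OC | intermediate
12 | (4R)-4-hydroxy-7-methylocta-1,6-dien-3-one | CC(C)=CC[C@@H](O)C(=O)C=C | intermediate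
13 | {[(1Z)-1-[(4-methoxybenzyl)oxy]-3-methylbuta-1,3-dien-2-yl]oxy}di(propan-2-yl)silyl trifluoromethanesulfonate (not isolated) | COc1ccc(CO/C=C(\O[Si](C(C)C)(C(C)C)OS(=O)(=O)C(F)(F)F)C(C)=C)cc1 | intermediate
14 | (4R)-4-[({[(1Z)-1-[(4-methoxybenzyl)oxy]-3-methylbuta-1,3-dien-2-yl]oxy}di(propan-2-yl)silyl)oxy]-7-methylocta-1,6-dien-3-one | COc1ccc(CO/C=C(\O[Si](C(C)C)(C(C)C)O[C@H](CC=C(C)C)C(=O)C=C)C(C)=C)cc1 | intermediate
15 | (5R,7R,11R)-11-[(4-methoxybenzyl)oxy]-10-methyl-5-(3-methylbut-2-en-1-yl)-3,3-di(propan-2-yl)-2,4-dioxa-3-silabicyclo[5.3.1]undec-1(10)-en-6-one | O=C1[C@@H]2CCC(C)=C(O[Si](C(C)C)(C(C)C)O[C@@H]1CC=C(C)C)[C@@H]2OCc3ccc(OC)cc3 | intermediate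
16 | (5R,7S,11R)-11-[(4-methoxybenzyl)oxy]-10-methyl-6-methylidene-5-(3-methylbut-2-en-1-yl)-3,3-di(propan-2-yl)-2,4-dioxa-3-silabicyclo[5.3.1]undec-1(10)-ene | C=C1[C@@H]2CCC(C)=C(O[Si](C(C)C)(C(C)C)O[C@@H]1CC=C(C)C)[C@@H]2OCc3ccc(OC)cc3 | intermediate
17 | {[(3R)-2-{(1S,2R)-2-[(4-methoxybenzyl)oxy]-4-methyl-3-oxocyclohex-4-en-1-yl}-6-methylhepta-1,5-dien-3-yl]oxy}di(propan-2-yl)silyl acetate (not isolated) | C=C([C@@H](CC=C(C)C)O[Si](C(C)C)(C(C)C)OC(C)=O)[C@@H]1CC=C(C)C(=O)[C@@H]1OCc1ccc(OC)cc1 | intermediate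
18 | (5S,6R)-5-[(3R)-3-hydroxy-6-methylhepta-1,5-dien-2-yl]-6-[(4-methoxybenzyl)oxy]-2-methylcyclohex-2-en-1-one | C=C([C@@H](CC=C(C)C)O)[C@@H]1CC=C(C)C(=O)[C@@H]1OCc1ccc(OC)cc1 | intermediate
19 | angelic acid, (2Z)-2-methylbut-2-enoic acid | C/C=C(/C)C(=O)O | starting material
20 | (3S)-2-{(1S,2R)-2-[(4-methoxybenzyl)oxy]-4-methyl-3-oxocyclohex-4-en-1-yl}-6-methylhepta-1,5-dien-3-yl (2Z)-2-methylbut-2-enoate | C=C([C@H](CC=C(C)C)OC(=O)/C(C)=C\C)[C@@H]1CC=C(C)C(=O)[C@@H]1OCc1ccc(OC)cc1 | intermediate
21 | (3S)-2-{(1S,2R,3S)-3-hydroxy-2-[(4-methoxybenzyl)oxy]-4-methylcyclohex-4-en-1-yl}-6-methylhepta-1,5-dien-3-yl (2Z)-2-methylbut-2-enoate | C=C([C@H](CC=C(C)C)OC(=O)/C(C)=C\C)[C@@H]1CC=C(C)[C@H](O)[C@@H]1OCc1ccc(OC)cc1 | intermediate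
22 | epoxy alcohol: C3–C4 epoxide of 21, epoxide oxygen cis to C5–OH, C6–OPMB and the C1 side chain | C=C([C@H](CC=C(C)C)OC(=O)/C(C)=C\C)[C@@H]1C[C@@H]2O[C@]2(C)[C@H](O)[C@@H]1OCc1ccc(OC)cc1 | intermediate
23 | angelic 2,4,6-trichlorobenzoic anhydride (not isolated) | C/C=C(/C)C(=O)OC(=O)c1c(Cl)cc(Cl)cc1Cl | intermediate
24 | bis-angelate PMB ether: 22 with the C5 hydroxyl esterified as the (2Z)-2-methylbut-2-enoate | C=C([C@H](CC=C(C)C)OC(=O)/C(C)=C\C)[C@@H]1C[C@@H]2O[C@]2(C)[C@H](OC(=O)/C(C)=C\C)[C@@H]1OCc1ccc(OC)cc1 | intermediate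
25 | bis-epoxide PMB ether: 24 with the prenyl alkene converted into the (R)-3,3-dimethyloxiran-2-yl group; the 6-O-(4-methoxybenzyl) ether of the target | C=C([C@H](C[C@H]1OC1(C)C)OC(=O)/C(C)=C\C)[C@@H]1C[C@@H]2O[C@]2(C)[C@H](OC(=O)/C(C)=C\C)[C@@H]1OCc1ccc(OC)cc1 | intermediate
26 | CNP0296086.3 | C=C([C@H](C[C@H]1OC1(C)C)OC(=O)/C(C)=C\C)[C@@H]1C[C@@H]2O[C@]2(C)[C@H](OC(=O)/C(C)=C\C)[C@@H]1O | target

**Step count.** Total: 16 steps. Longest linear sequence: 14 steps (steps 3–6, then 7–16).

**Steps most likely to fail**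

Step 8. The tethered cycloaddition may lose facial control (the C8 group shielding the wrong face) or regiocontrol (bonding of C1 to C3), or the silyl enol ether may hydrolyse before it cyclises. The fallback sets out from 4 and 12 and comes back at 18. Ketone 4 is converted with t-BuMe2SiOTf/Et3N into tert-butyl({(1Z)-1-[(4-methoxybenzyl)oxy]-3-methylbuta-1,3-dien-2-yl}oxy)dimethylsilane F1. F1 and free hydroxy enone 12 are then combined without a tether, in toluene at ambient temperature or with MgBr2·OEt2 in CH2Cl2 at −78 °C, in a Masamune-type Diels–Alder reaction. The α′-hydroxy enone reacts as its hydrogen-bonded or chelated s-cis form with the diene anti to the prenyl CH2, which predicts the same facial sense and gives the silyl enol ether cycloadduct F2. Cp2TiMe2 methylenates the side-chain ketone to the methylidene compound F3, and Pd(OAc)2 then gives 18 directly. In this variant regiocontrol rests only on the 1-alkoxy and 3-methyl groups of the diene.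

Step 10. Silicon-to-palladium transfer at the hindered bridgehead dialkoxysilyl enol ether may be slow, or β-hydride elimination may go toward the methyl group. The fallback sets out from 16 and comes back at 18. PhSeCl (1.0 equiv, CH2Cl2, −78 °C) selenenylates the far more nucleophilic enol ether carbon C4; after aqueous work-up this gives the α-phenylselanyl ketone silanol F4, whose new C4 stereocenter is lost again. H2O2/pyridine then triggers selenoxide syn-elimination to the enone silanol F5, and HF·pyridine gives 18.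

Step 11. The hindered allylic alcohol may be activated incompletely, or react by SN2′ substitution or elimination, or the angelate may isomerise. The fallback sets out from 18 and comes back at 20. A Mitsunobu reaction with the more acidic chloroacetic acid gives the inverted chloroacetate F6. Brief methanolysis (catalytic K2CO3, MeOH, 0 °C) releases the (S)-alcohol F7, which is acylated with mixed anhydride 23 under the conditions of step 14 to give 20.

Further compounds
F1 | step 8 | tert-butyl({(1Z)-1-[(4-methoxybenzyl)oxy]-3-methylbuta-1,3-dien-2-yl}oxy)dimethylsilane | COc1ccc(CO/C=C(\O[Si](C)(C)C(C)(C)C)C(C)=C)cc1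
F2 | step 8 | (2R)-1-{3-[(tert-butyldimethylsilyl)oxy]-2-[(4-methoxybenzyl)oxy]-4-methylcyclohex-3-en-1-yl}-2-hydroxy-5-methylhex-4-en-1-one, ring configured as in 15 | CC(C)=CC[C@@H](O)C(=O)[C@@H]1CCC(C)=C(O[Si](C)(C)C(C)(C)C)[C@@H]1OCc1ccc(OC)cc1
F3 | step 8 | (3R)-2-{3-[(tert-butyldimethylsilyl)oxy]-2-[(4-methoxybenzyl)oxy]-4-methylcyclohex-3-en-1-yl}-6-methylhepta-1,5-dien-3-ol, ring configured as in 16 | C=C([C@@H](CC=C(C)C)O)[C@@H]1CCC(C)=C(O[Si](C)(C)C(C)(C)C)[C@@H]1OCc1ccc(OC)cc1
F4 | step 10 | α-phenylselanyl ketone silanol: 2-(phenylselanyl) derivative of the 2,3-dihydro form of 18 carrying a hydroxydi(propan-2-yl)silyl group on the C8 oxygen | C=C([C@@H](CC=C(C)C)O[Si](O)(C(C)C)C(C)C)[C@@H]1CCC(C)([Se]c2ccccc2)C(=O)[C@@H]1OCc1ccc(OC)cc1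
F5 | step 10 | enone silanol: 18 carrying a hydroxydi(propan-2-yl)silyl group on the C8 oxygen | C=C([C@@H](CC=C(C)C)O[Si](O)(C(C)C)C(C)C)[C@@H]1CC=C(C)C(=O)[C@@H]1OCc1ccc(OC)cc1
F6 | step 11 | (3S)-2-{(1S,2R)-2-[(4-methoxybenzyl)oxy]-4-methyl-3-oxocyclohex-4-en-1-yl}-6-methylhepta-1,5-dien-3-yl chloroacetate | C=C([C@H](CC=C(C)C)OC(=O)CCl)[C@@H]1CC=C(C)C(=O)[C@@H]1OCc1ccc(OC)cc1
F7 | step 11 | (5S,6R)-5-[(3S)-3-hydroxy-6-methylhepta-1,5-dien-2-yl]-6-[(4-methoxybenzyl)oxy]-2-methylcyclohex-2-en-1-one | C=C([C@H](CC=C(C)C)O)[C@@H]1CC=C(C)C(=O)[C@@H]1OCc1ccc(OC)cc1
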